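**Minutes: the flask, partner doubled or precatalyst raised**

The meeting resolved to bracket both asked factors before estimating either.

| flask | starting material | partner | precatalyst | remark |
|---|---|---|---|---|
| zeta | 0.21 M | 0.70 equiv | 0.66 mol% | run made earlier |
| epsilon | 0.32 M | 0.70 equiv | 0.66 mol% | run made earlier |
| gamma | 0.43 M | 0.70 equiv | 0.99 mol% | run made earlier |
| flask | 0.43 M | 0.700 equiv | 0.66 mol% |  |

| zeta: time / h | zeta: target / % | epsilon: time / h | epsilon: target / % | gamma: time / h | gamma: target / % |
|---|---|---|---|---|---|
| 0.333 | 7 | 0.833 | 35 | 0.333 | 14 |
| 1.00 | 29 | 1.50 | 58 | 1.00 | 60 |
| 2.00 | 53 | 2.50 | 71 | 2.00 | 68 |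
| 3.00 | 61 | 3.00 | 66 | 3.00 | 71 |
| 4.00 | 65 | 4.00 | 69 | 4.00 | 70 |

(scatter of a reading: 1.5 percentage points)

* factor on the rate of making target when 10% of the starting material are converted if partner is charged twice over
* factor on the rate when 10% of the starting material are converted if precatalyst is charged at 3 mol% instead

The first speaker noted that epsilon and gamma level off near the partner charge, gamma reading 71% at 3.00 h, and so took partner as the limiting reagent. The second pointed to the start of gamma: target rose by a factor of 4.29 while time rose by 3.00. She read this acceleration as precatalyst still activating.

The first speaker then proposed the ceiling factor: the ratio of an amount after the change to that before it, at the mark of 10% conversion, for a rate first order in that amount. For precatalyst at 3 mol%, taking the charges, it is 4.55. For doubled partner, counting one partner per starting material converted, c(partner) gives 2.17. The second speaker answered that a faster run meets the mark earlier, with less activated, so she estimated the lower end as the square root: 2.13 and 1.47. The meeting committed to these brackets, not to single values.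

The forecast gives 1.6 for doubled partner and 2.4 for the higher loading, arguing that “Faster runs reach it sooner, with less catalyst active”.

The simulation gives 1.90 and 2.83.

    partner + precatalyst → free catalyst + spent reagent (k = 0.00110 L mol⁻¹ s⁻¹)
    2 starting material → self-condensation product (k = 1.50 × 10⁻⁴ L mol⁻¹ s⁻¹)
    catalyst intermediate B → free catalyst + target (k = 0.180 s⁻¹)
    partner + free catalyst ⇌ catalyst intermediate A (K = 3.70 L mol⁻¹, k = 0.800 L mol⁻¹ s⁻¹)
    starting material + catalyst intermediate A → catalyst intermediate B (k = 4.80 L mol⁻¹ s⁻¹)

Both factors stand inside their brackets, above the square roots and below the ceilings. The doubled-partner flask reaches 0.876 of its ceiling, the 3 mol% flask 0.622 of its own. In the flask as charged, starting material also goes without catalyst: at 0.400 h, self-condensation product stands at 14.0% beside target at 16.2%. That step is one reason, not the main one, for the flask's rate of 0.160 M h⁻¹ at the mark: the same run without it gives 1.59 times that rate.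

All runs stem from a simulated flask for an exercise; scatter was added.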